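- Pool the readings; don't read the plateau.

| flask | left-handed substrate | right-handed substrate | reagent | remark | time |
|---|---|---|---|---|---|
| red | 0.16 M | 0.16 M | 0.042 M | run made earlier |  |
| teal | 0.16 M | 0.16 M | 0.44 M | run made earlier |  |
| ash | 0.16 M | 0.16 M | 0.0400 M |  | 8.0 min |
| maple | 0.16 M | 0.16 M | 0.120 M |  | 8.0 min |
| cedar | 0.16 M | 0.16 M | 0.400 M |  | 8.0 min |

| run | time / min | left-handed product / % | right-handed product / % | left-handed substrate / % |
|---|---|---|---|---|
| red | 0.417 | 4 | 0 | 35 |
| red | 0.833 | 1 | 3 | 26 |
| red | 1.50 | 5 | 0 | 24 |
| red | 3.00 | 2 | 1 | 12 |
| red | 6.00 | 3 | 4 | 1 |
| teal | 0.500 | 8 | 9 | 25 |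
| teal | 1.33 | 13 | 8 | 15 |
| teal | 2.50 | 14 | 7 | 3 |
| teal | 4.00 | 19 | 7 | 3 |
| teal | 6.00 | 18 | 10 | 2 |

(readings scatter by 2 percentage points)

- reagent is single-handed; left-handed substrate and right-handed substrate are mirror images of each other, charged as a racemate, each of them at the stated concentration
- the analysis behind the earlier runs scatters by 2 percentage points, standard deviation
- an excess is the difference of the two amounts in percent of their sum
- "hardly changes" means that all values lie within two and a half points (for a concentration: within two and a half percent of the largest)
- the handed part of reagent does not stay in what it makes, so the products of the two hands are mirror images too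

- excess of left-handed product over right-handed product at the end for ash, maple, cedar, in this order
- the course of these numbers from the first flask to the last (rises, then falls / falls, then rises / rises all the way / falls all the way / hardly changes)

- Divide the two capture rates, with kL and kR the rate constants of reagent on left-handed and on right-handed substrate: d[left-handed product]/d[right-handed product] = kL[left-handed substrate]/(kR[right-handed substrate]). Time and [reagent] drop out.
- Set the two substrate concentrations equal. That is fair while a loss common to both hands dominates.
- Test it on the left hand. At 6.00 min in teal, left-handed product reads 37.5% of the left-handed substrate lost. At 6.00 min in red it reads 6.12%. In both runs these readings put more of the loss elsewhere than in left-handed product.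
- Take the ratio as kL/kR. This is the selectivity factor: left-handed product made per right-handed product made from equal substrate concentrations. The pooled readings then estimate it.
- Sum the 10 readings of each product over both runs. Left-handed gives 87.0%, right-handed 49.0%.
- Read the factor as 1.78. The excess is then 27.9%, give or take 6.6 percentage points.
- Commit to that reckoning: about that excess in each of the 3 flasks, and a row that hardly changes.
- Set the forecast beside it: 48%, 45%, 38%, falls all the way, on the ground that “capture competes with waste and the faster hand saturates”. Its last value is still higher than mine.
- Now the flasks: 27.6%, 27.2%, 25.7%, and the row hardly changes.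

    reagent + left-handed substrate → left-handed product (k = 0.0460 /M/s)
    reagent + right-handed substrate → right-handed product (k = 0.0260 /M/s)
    left-handed substrate ⇌ achiral form (K = 0.660, k = 0.0380 /s)
    right-handed substrate ⇌ achiral form (K = 0.660, k = 0.0380 /s)
    achiral form → side product (k = 0.0370 /s)
    reagent ⇌ dormant form (K = 4.90, k = 0.0540 /s)
    reagent → decomposition product (k = 4.40 × 10⁻⁵ /s)

- In ash, left-handed substrate goes to the achiral form 170 times faster than to left-handed product at 8.00 min, and right-handed substrate goes 280 times faster than to right-handed product at 1.51 min, each counting the forward step alone. Dividing the left-handed product at 8.00 min by 1.78 gives 1.16% right-handed product for ash, against 1.17% in the flask, and 9.64% for cedar, against 10.1%.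

(The earlier runs and the new flask stem from a simulated flask with made-up constants; noise was put on by code.)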